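The route rests on disconnecting C7–C11 of the α-methylene-γ-lactone (ring B), which is trans-fused at C6–C7 to the ten-membered carbocycle (ring A). The feature exploited is the anti array of the C7–C11 and C8–O bonds beside O6. This array is the imprint of an SN2 opening of a trans-7,8-epoxide by a carbon tethered to O6. The precursor is therefore an acyclic Sharpless epoxy alcohol esterified with diethylphosphonoacetic acid. In one operation its carbanion closes ring B (5-exo-tet, inversion at C7), frees the C8 hydroxyl and, with formaldehyde, installs the C13 methylene. Ring-closing metathesis at C1=C10, methacrylation and desilylation finish the synthesis.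

Key step: step 12

Remark on numbering: germacrane numbering is used throughout.
- Ring A is C1–C10. It holds the C1=C10 olefin, C15H2O on C4, the lactone oxygen O6 on C6, the ester oxygen O8 on C8 and C14H2O on C10.
- Ring B is C6, C7, C11, C12(=O) and O6. C13 is the methylene on C11.
- TBS is tert-butyldimethylsilyl.

Remark on the olefin: C1=C10 of the target is E by the CIP rules (C14 outranks C9), but the ring carbons C2 and C9 are cis, so it is a cis ring olefin.

Step 1
Reactants: 1 hex-5-enoyl chloride; 2 (4R)-4-benzyl-1,3-oxazolidin-2-one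
Product: 3 (4R)-4-benzyl-3-(hex-5-enoyl)-1,3-oxazolidin-2-one
Conditions: 2, n-BuLi, THF, −78 °C; then 1, −78 → 0 °C
Reagents that add atoms: none
Why: N-Acylation of the lithiated oxazolidinone with an acid chloride is the standard way to load an Evans auxiliary and creates no stereocentre.

Step 2
Reactants: 3 (4R)-4-benzyl-3-(hex-5-enoyl)-1,3-oxazolidin-2-one; 4 tert-butyl bromoacetate
Product: 5 tert-butyl (3S)-3-{[(4R)-4-benzyl-2-oxo-1,3-oxazolidin-3-yl]carbonyl}hept-6-enoate
Conditions: NaN(SiMe3)2, THF, −78 °C; then 4, −78 → −40 °C
Reagents that add atoms: none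
Why: Evans asymmetric alkylation: the chelated sodium Z-enolate is shielded on one face by the benzyl group of the 4R auxiliary, so the reactive α-bromo ester should enter from the other face and set C4 as S.

Step 3
Reactants: 5 tert-butyl (3S)-3-{[(4R)-4-benzyl-2-oxo-1,3-oxazolidin-3-yl]carbonyl}hept-6-enoate
Product: 6 tert-butyl (3S)-3-(hydroxymethyl)hept-6-enoate
Conditions: LiBH4, MeOH (1 equiv), Et2O, 0 °C
Reagents that add atoms: none
Why: Reductive auxiliary cleavage: LiBH4 attacks the activated exocyclic imide carbonyl far faster than the hindered tert-butyl ester or the isolated alkene, and C4 is not enolised under these conditions.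

Step 4
Reactants: 6 tert-butyl (3S)-3-(hydroxymethyl)hept-6-enoate
Product: 7 tert-butyl (3S)-3-(TBS-oxymethyl)hept-6-enoate
Conditions: TBSCl, imidazole, CH2Cl2, 0 °C → rt
Reagents that add atoms: tert-butyldimethylsilyl chloride CC(C)(C)[Si](C)(C)Cl
Why: Standard imidazole-promoted silylation of a primary alcohol, which also blocks lactonisation onto the ester.

Step 5
Reactants: 7 tert-butyl (3S)-3-(TBS-oxymethyl)hept-6-enoate
Product: 8 (3S)-3-(TBS-oxymethyl)hept-6-enal (C1–C6 fragment, C6 = CHO)
Conditions: iBu2AlH (1.05 equiv), CH2Cl2, −78 °C; aq. potassium sodium tartrate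
Reagents that add atoms: none
Why: Partial ester reduction: at −78 °C the aluminium hemiacetal from a tert-butyl ester persists until work-up, so the reaction should stop at the aldehyde, whose stereocentre is β to the carbonyl and cannot epimerise.

Step 6
Reactants: 9 2-methylidenepropane-1,3-diol
Product: 10 2-(TBS-oxymethyl)prop-2-en-1-ol
Conditions: NaH (1.0 equiv), THF, 0 °C → rt; TBSCl (1.0 equiv)
Reagents that add atoms: tert-butyldimethylsilyl chloride CC(C)(C)[Si](C)(C)Cl
Why: Monosilylation of a symmetrical diol through its sparingly soluble monosodium alkoxide, which reacts once with the silyl chloride.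

Step 7
Reactants: 10 2-(TBS-oxymethyl)prop-2-en-1-ol
Product: 11 [2-(bromomethyl)prop-2-en-1-yl]oxy-TBS
Conditions: CBr4, PPh3, CH2Cl2, 0 °C
Reagents that add atoms: carbon tetrabromide BrC(Br)(Br)Br
Why: The Appel reaction converts the primary allylic alcohol into the bromide under neutral conditions that the silyl ether tolerates, and direct and allylic displacement give the same product.

Step 8
Reactants: 11 [2-(bromomethyl)prop-2-en-1-yl]oxy-TBS; 12 ethynylmagnesium bromide
Product: 13 (2-methylidenepent-4-yn-1-yl)oxy-TBS (C7–C10 and C14 fragment)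
Conditions: 12 (1.5 equiv), CuBr·SMe2 (10 mol %), THF, 0 °C → rt
Reagents that add atoms: none
Why: Copper-catalysed coupling of an alkynyl Grignard reagent with an allylic bromide gives the skipped enyne, and the symmetry of the 2-substituted allyl unit makes α and γ attack degenerate.

Step 9
Reactants: 13 (2-methylidenepent-4-yn-1-yl)oxy-TBS; 8 (3S)-3-(TBS-oxymethyl)hept-6-enal
Product: 16 (4E,6R,8S)-2,8-bis(TBS-oxymethyl)dodeca-1,4,11-trien-6-ol, via alkenylborane 14 (not isolated), via alkenylzinc 15 (not isolated)
Conditions: 13, Cy2BH (1.0 equiv), toluene, 0 °C → rt; Et2Zn, −78 °C; (−)-MIB [(2S)-3-exo-morpholinoisoborneol, 5 mol %]; 8 added slowly, −10 °C; aq. NH4Cl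
Reagents that add atoms: none
Why: Hydroboration, boron-to-zinc exchange and catalytic asymmetric alkenylzinc addition: syn hydroboration of the terminal alkyne (much faster than of the 1,1-disubstituted alkene) fixes the E geometry of C7=C8, and the (−)-MIB zinc complex should deliver the alkenyl group to the Si face of 8 as in the parent dialkylzinc additions, setting C6 as R.

Step 10
Reactants: 16 (4E,6R,8S)-2,8-bis(TBS-oxymethyl)dodeca-1,4,11-trien-6-ol
Product: 17 (4S,6R,7R,8R)-trans-7,8-epoxy-6-ol
Conditions: Ti(OiPr)4 (20 mol %), D-(−)-diisopropyl tartrate (24 mol %), t-BuOOH (1.5 equiv, decane), 4 Å MS, CH2Cl2, −20 °C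
Reagents that add atoms: tert-butyl hydroperoxide CC(C)(C)OO
Why: Sharpless asymmetric epoxidation in its matched sense: for a 6R E-allylic alcohol the D-(−)-tartrate catalyst is the fast-reacting combination and should give the anti (erythro) 7R,8R epoxide, any 6S epimer stays behind as in a kinetic resolution, and the two non-allylic alkenes are not touched.

Step 11
Reactants: 17 (4S,6R,7R,8R)-trans-7,8-epoxy-6-ol; 18 diethylphosphonoacetic acid
Product: 19 O6-(diethylphosphonoacetyl) ester of 17
Conditions: 18, DCC, DMAP (10 mol %), CH2Cl2, 0 °C → rt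
Reagents that add atoms: none
Why: Steglich esterification acylates the secondary C6 hydroxyl under near-neutral conditions that avoid Payne rearrangement and epoxide opening, with all stereocentres unchanged.

Step 12
Reactants: 19 O6-(diethylphosphonoacetyl) ester of 17
Product: 21 (4S,6R,7R,8R)-seco α-methylene-γ-lactone with free 8-OH, via phosphono lactone 20 (not isolated)
Conditions: LiN(SiMe3)2 (1.05 equiv), LiClO4 (1.5 equiv), THF, −78 → 45 °C; then (CH2O)n (5 equiv), 45 °C; aq. NH4Cl
Reagents that add atoms: formaldehyde (from paraformaldehyde) C=O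
Why: Proposed new method: LiN(SiMe3)2 deprotonates the phosphonoacetate, carbanion carbon C11 (tied to C7 through C12, O6 and C6) attacks epoxide carbon C7 anti to the C7–O bond, the C8 alkoxide then takes the acidic C11–H to leave the phosphonate carbanion of 20, and this olefinates formaldehyde (Horner–Wadsworth–Emmons) to create C11=C13. The closest known reaction types are the cyclisation of stabilised carbanions onto epoxides (Stork epoxynitrile cyclisation), the base-induced C-2 opening of 2,3-epoxy alcohol carbamates to five-membered rings and the formaldehyde olefination of α-phosphono lactones, whereas a C–C closure through the ester tether of an epoxy alcohol is the untested part. Ring B closes 5-exo-tet, and since the charge is carried largely by the exocyclic phosphoryl group the in-ring ester can twist out of conjugation, which should relax the 5-(enolendo) restriction just as in Lacey–Dieckmann and butenolide-forming intramolecular olefinations. C7 is fixed by SN2 inversion of the epoxide carbon, C8 keeps its C–O bond and hence its configuration, and the anti relation between O6 and the epoxide oxygen translates into the trans C6/C7 fusion. The step needs attack at C7 rather than C8 (secured by the three-atom tether and the collinear exo trajectory, the 6-endo path being misaligned), C- rather than O-alkylation (soft doubly stabilised carbanion, lithium on the epoxide oxygen) and no acyl shift to O8 (the 8,12-lactone would be cis-disubstituted and the carbanionic lactone is a poor electrophile). Lithium as counter-ion and a ceiling of 45 °C should hold back phosphoryl migration to O8, the entry to Wadsworth–Emmons cyclopropanation.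

Step 13
Reactants: 21 (4S,6R,7R,8R)-seco α-methylene-γ-lactone with free 8-OH
Product: 22 (1(10)E,4S,6R,7R,8R)-14,15-bis(TBS-oxy)-8-hydroxygermacra-1(10),11(13)-dien-6,12-olide
Conditions: second-generation Hoveyda–Grubbs catalyst (10 mol %), 1,4-benzoquinone (20 mol %), toluene (1 mM, slow addition of 21, argon sparge), 80 °C
Reagents that add atoms: none
Why: Ring-closing metathesis: the ruthenium alkylidene should form at the monosubstituted C1 alkene and close on the 1,1-disubstituted C10 alkene, with both arms held on the trans-substituted ring B, the ten-membered ring favouring the olefin with C2 and C9 cis, and the electron-poor C11=C13 methylene staying out because its closure would need a bridged eight-membered ring.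

Step 14
Reactants: 22 (1(10)E,4S,6R,7R,8R)-14,15-bis(TBS-oxy)-8-hydroxygermacra-1(10),11(13)-dien-6,12-olide; 23 methacrylic anhydride
Product: 24 14,15-bis-TBS ether of the target
Conditions: 23 (3 equiv), Et3N, DMAP (0.3 equiv), CH2Cl2, 0 °C → rt
Reagents that add atoms: none
Why: DMAP-catalysed acylation of the only free hydroxyl (O8) proceeds with retention at C8 and is placed after the metathesis so that the methacrylate cannot compete as an olefin partner.

Step 15
Reactants: 24 14,15-bis-TBS ether of the target
Product: 25 target, (1(10)E,4S,6R,7S,8R)-14,15-dihydroxy-8-(methacryloyloxy)germacra-1(10),11(13)-dien-6,12-olide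
Conditions: HF·pyridine, pyridine, THF, 0 °C → rt
Reagents that add atoms: none
Why: Fluoride-mediated cleavage of both primary silyl ethers under buffered, weakly acidic conditions should spare the two conjugate acceptors, both ester linkages and all stereocentres.

Compound list
1 | hex-5-enoyl chloride | C=CCCCC(=O)Cl | starting material
2 | (4R)-4-benzyl-1,3-oxazolidin-2-one | O=C1N[C@H](Cc2ccccc2)CO1 | starting material
3 | (4R)-4-benzyl-3-(hex-5-enoyl)-1,3-oxazolidin-2-one | C=CCCCC(=O)N1[C@H](Cc2ccccc2)COC1=O | intermediate
4 | tert-butyl bromoacetate | CC(C)(C)OC(=O)CBr | starting material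
5 | tert-butyl (3S)-3-{[(4R)-4-benzyl-2-oxo-1,3-oxazolidin-3-yl]carbonyl}hept-6-enoate | C=CCC[C@H](C(=O)N1[C@H](Cc2ccccc2)COC1=O)CC(=O)OC(C)(C)C | intermediate
6 | tert-butyl (3S)-3-(hydroxymethyl)hept-6-enoate | C=CCC[C@H](CO)CC(=O)OC(C)(C)C | intermediate
7 | tert-butyl (3S)-3-{[(tert-butyldimethylsilyl)oxy]methyl}hept-6-enoate | C=CCC[C@H](CO[Si](C)(C)C(C)(C)C)CC(=O)OC(C)(C)C | intermediate
8 | (3S)-3-{[(tert-butyldimethylsilyl)oxy]methyl}hept-6-enal | C=CCC[C@H](CO[Si](C)(C)C(C)(C)C)CC=O | intermediate
9 | 2-methylidenepropane-1,3-diol | C=C(CO)CO | starting material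
10 | 2-{[(tert-butyldimethylsilyl)oxy]methyl}prop-2-en-1-ol | C=C(CO)CO[Si](C)(C)C(C)(C)C | intermediate
11 | {[2-(bromomethyl)prop-2-en-1-yl]oxy}(tert-butyl)dimethylsilane | C=C(CBr)CO[Si](C)(C)C(C)(C)C | intermediate
12 | ethynylmagnesium bromide | C#C[Mg]Br | starting material
13 | tert-butyl(dimethyl)[(2-methylidenepent-4-yn-1-yl)oxy]silane | C#CCC(=C)CO[Si](C)(C)C(C)(C)C | intermediate
14 | (E)-alkenyl(dicyclohexyl)borane from 13 (boron on C7) | C=C(C/C=C/B(C1CCCCC1)C1CCCCC1)CO[Si](C)(C)C(C)(C)C | intermediate
15 | (E)-alkenyl(ethyl)zinc from 14 (zinc on C7) | C=C(C/C=C/[Zn]CC)CO[Si](C)(C)C(C)(C)C | intermediate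
16 | (4E,6R,8S)-2,8-bis({[tert-butyl(dimethyl)silyl]oxy}methyl)dodeca-1,4,11-trien-6-ol, in germacrane numbering the 4S,6R,7E allylic alcohol | C=CCC[C@H](CO[Si](C)(C)C(C)(C)C)C[C@@H](O)/C=C/CC(=C)CO[Si](C)(C)C(C)(C)C | intermediate
17 | (4S,6R,7R,8R)-trans-7,8-epoxide of 16, epoxide oxygen anti to the 6-OH in the zigzag projection | C=CCC[C@H](CO[Si](C)(C)C(C)(C)C)C[C@@H](O)[C@H]1O[C@@H]1CC(=C)CO[Si](C)(C)C(C)(C)C | intermediate
18 | diethylphosphonoacetic acid | CCOP(=O)(CC(=O)O)OCC | starting material
19 | O6-(diethylphosphonoacetyl) ester of 17, all stereocentres as in 17 | C=CCC[C@H](CO[Si](C)(C)C(C)(C)C)C[C@@H](OC(=O)CP(=O)(OCC)OCC)[C@H]1O[C@@H]1CC(=C)CO[Si](C)(C)C(C)(C)C | intermediate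
20 | trans-6,7-disubstituted α-(diethoxyphosphoryl)-γ-lactone with free 8-OH (present as its lithium carbanion, C11 undefined; C4, C6, C7, C8 arranged as in 21) | C=CCC[C@H](CO[Si](C)(C)C(C)(C)C)C[C@H]1OC(=O)C(P(=O)(OCC)OCC)[C@@H]1[C@H](O)CC(=C)CO[Si](C)(C)C(C)(C)C | intermediate
21 | (4S,6R,7R,8R)-seco α-methylene-γ-lactone: trans lactone on C6/C7, 8-OH, terminal alkene at C1, methylidene at C10 | C=CCC[C@H](CO[Si](C)(C)C(C)(C)C)C[C@H]1OC(=O)C(=C)[C@@H]1[C@H](O)CC(=C)CO[Si](C)(C)C(C)(C)C | intermediate
22 | (1(10)E,4S,6R,7R,8R)-14,15-bis(TBS-oxy)-8-hydroxygermacra-1(10),11(13)-dien-6,12-olide | O[C@@H]1C/C(CO[Si](C)(C)C(C)(C)C)=C\CC[C@H](CO[Si](C)(C)C(C)(C)C)C[C@H]2OC(=O)C(=C)[C@H]12 | intermediate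
23 | methacrylic anhydride | C=C(C)C(=O)OC(=O)C(C)=C | starting material
24 | (1(10)E,4S,6R,7S,8R)-14,15-bis(TBS-oxy)-8-(methacryloyloxy)germacra-1(10),11(13)-dien-6,12-olide | C=C(C)C(=O)O[C@@H]1C/C(CO[Si](C)(C)C(C)(C)C)=C\CC[C@H](CO[Si](C)(C)C(C)(C)C)C[C@H]2OC(=O)C(=C)[C@H]12 | intermediate
25 | (1(10)E,4S,6R,7S,8R)-14,15-dihydroxy-8-(methacryloyloxy)germacra-1(10),11(13)-dien-6,12-olide | C=C(C)C(=O)O[C@@H]1C/C(CO)=C\CC[C@H](CO)C[C@H]2OC(=O)C(=C)[C@H]12 | target

Total step count: 15. Longest linear sequence: 12 steps (steps 1–5, then 9–15).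

Steps most likely to fail

Step 12 (the labelled step).
- Risk: the closure may be too slow, because the ester prefers the rotamer that keeps C11 away from C7 and the carbanion must leave conjugation with the ring carbonyl. This would leave room for alkylation through the enolate oxygen or for phosphoryl migration to O8.
- Fallback: it uses known radical chemistry for the same bond, sets out from 17 and comes back at 21.
- Esterification: 17 is esterified with propiolic acid (DCC, DMAP, CH2Cl2, −20 °C) to the epoxy propiolate F1.
- Cyclisation: F1 is added slowly to Cp2TiCl (from Cp2TiCl2 and Mn dust, 2,4,6-collidine hydrochloride, 1,4-cyclohexadiene, THF, rt).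
- Mechanism: single-electron transfer from trivalent titanium opens the epoxide to the β-titanoxy radical at C7. This is the regiochemistry that such reductions of 2,3-epoxy alcohol derivatives show when they give 1,3-diols. The radical closes 5-exo-dig on alkyne carbon C11, the vinyl radical abstracts hydrogen, and hydrolysis of the O8–Ti bond gives 21.
- Precedent: titanocene chloride epoxide opening with 5-exo closure on alkynes is established, and so is the closure of β-acyloxyalkyl radicals on propiolates to α-methylene lactones.
- Stereochemistry: C8 keeps the epoxide configuration, and C7 is set by the trans preference of the ring closure relative to the C5 chain.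

Step 13.
- Risk: oligomerisation by cross metathesis may outrun closure of the strained ten-membered ring, and the ruthenium alkylidene may be drained by the conjugated C11=C13 methylene.
- Fallback: it takes that olefin out of the substrate, sets out from 20 and comes back at 22.
- Isolation of 20: step 12 is quenched with aq. NH4Cl before paraformaldehyde is added, so that 20 is isolated.
- Sequence: metathesis under the conditions of step 13 closes ring A to the macrocyclic α-phosphono lactone F2. Horner–Wadsworth–Emmons olefination (K2CO3, aq. HCHO, THF, rt) then installs C13 and gives 22.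

Step 9.
- Risk: poor facial selectivity with an α-unbranched aliphatic aldehyde, and competing ethyl transfer.
- Fallback: it replaces catalyst control by resolution and inversion, sets out from 13 and 8 and comes back at 16 and 17.
- Addition: hydrozirconation of 13 (Cp2Zr(H)Cl, CH2Cl2), exchange with Me2Zn and addition to 8 without ligand give 16 together with its 6S epimer F3.
- Resolution: the conditions of step 10 then act as a Sharpless kinetic resolution. Only the matched 16 is epoxidised to 17, and F3 is recovered.
- Recycling: a Mitsunobu reaction (4-nitrobenzoic acid, DIAD, PPh3, THF) inverts C6 of F3 to the 6R 4-nitrobenzoate F4. Methanolysis (K2CO3, MeOH) returns 16.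

Further compounds
F1 | step 12 | O6-propioloyl ester of 17 (epoxy propiolate) | C=CCC[C@H](CO[Si](C)(C)C(C)(C)C)C[C@@H](OC(=O)C#C)[C@H]1O[C@@H]1CC(=C)CO[Si](C)(C)C(C)(C)C
F2 | step 13 | macrocyclic α-(diethoxyphosphoryl) lactone, 22 with P(O)(OEt)2 and H on C11 in place of the methylene | O[C@@H]1C/C(CO[Si](C)(C)C(C)(C)C)=C\CC[C@H](CO[Si](C)(C)C(C)(C)C)C[C@H]2OC(=O)C(P(=O)(OCC)OCC)[C@H]12
F3 | step 9 | 6S epimer of 16 | C=CCC[C@H](CO[Si](C)(C)C(C)(C)C)C[C@H](O)/C=C/CC(=C)CO[Si](C)(C)C(C)(C)C
F4 | step 9 | 6R 4-nitrobenzoate of 16 | C=CCC[C@H](CO[Si](C)(C)C(C)(C)C)C[C@@H](OC(=O)c1ccc(cc1)[N+](=O)[O-])/C=C/CC(=C)CO[Si](C)(C)C(C)(C)C
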